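**Retrosynthetic overview**
- The target is opened at its 5-OH to the 5-O-methyl ether (3,5,6,7,8,4'-hexamethoxyflavone); the C4 carbonyl directs the final peri demethylation. The 3-OMe goes back to a flavonol and then to tangeretin by oxidation of the C2=C3 alkene.
- Feature on which the route rests: the C4 carbonyl sits between C4a of the hexasubstituted A ring and C3 of the C2=C3 alkene, with the C8a oxygen ortho to C4a. C4 can therefore enter as carbon monoxide between an aryl iodide at C4a and the terminal carbon of 4-ethynylanisole, and the C8a phenol then closes O1–C2.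
- Key disconnection of tangeretin: C4a–C4, C4–C3 and O1–C2, giving 2-iodo-3,4,5,6-tetramethoxyphenol, CO and 4-ethynylanisole.
- The iodophenol comes from 1,2,3,4-tetramethoxybenzene by ortho-lithiation–borylation–oxidation and iodination at the one remaining ring carbon.
- Ring order: rings A and B are bought; the pyranone C ring is the only ring formed (step 3).

Key step: step 3

Remark: the target has no stereocentre and no stereogenic double bond, so no stereocontrol is needed; the only chiral species on the route is the racemic, non-isolated epoxide 11.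

**Route**

Step 1
Reactants: 1 1,2,3,4-tetramethoxybenzene
Product: 4 2,3,4,5-tetramethoxyphenol, via aryllithium 2 (not isolated), via dimethyl arylboronate 3 (not isolated)
Conditions: n-BuLi, TMEDA, THF, 0 °C to rt; B(OMe)3, −78 °C to rt; AcOH, 30% aq. H2O2, 0 °C to rt
Reagents that add atoms: hydrogen peroxide, OO
Why: The two ring hydrogens of 1 are equivalent and each is ortho to a methoxy group, so directed ortho-metalation gives a single aryllithium, which is trapped as the boronate and oxidised at the C–B bond to the phenol (directed ortho-metalation–borylation–oxidation).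

Step 2
Reactants: 4 2,3,4,5-tetramethoxyphenol
Product: 5 2-iodo-3,4,5,6-tetramethoxyphenol
Conditions: NIS (1.05 equiv), MeCN, 0 °C, dark
Reagents that add atoms: N-iodosuccinimide, O=C1CCC(=O)N1I
Why: Electrophilic aromatic iodination of a strongly activated phenol whose only unsubstituted ring carbon is ortho to the hydroxyl, so the regiochemistry is forced and the mild iodine source should spare the ring from oxidation to a quinone.

Step 3
Reactants: 5 2-iodo-3,4,5,6-tetramethoxyphenol, 6 4-ethynylanisole, 7 carbon monoxide
Product: 10 5,6,7,8-tetramethoxy-2-(4-methoxyphenyl)chromen-4-one (tangeretin), via ynone 8 (not isolated), via diethylamino enone 9 (not isolated)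
Conditions: PdCl2(dppf) (5 mol %), CO (20 bar), Et2NH (solvent and base), 120 °C, autoclave
Reagents that add atoms: none
Why: Pd(0) inserts into the C–I bond of 5, CO inserts to give the aroylpalladium, and coupling with the acetylide generated from 6 by Et2NH (copper-free carbonylative Sonogashira) forms C4a–C4 and C4–C3 in ynone 8. Et2NH then adds to the ynone to give β-aminoenone 9, and the C8a phenol closes the pyranone at the carbon that becomes C2 by 6-endo-trig oxa-Michael addition and loss of Et2NH, forming O1–C2 (net 6-endo-dig on 8). The closest known reaction type is the palladium-catalysed carbonylative annulation of ortho-iodophenols with terminal arylacetylenes in a secondary amine, which is established for methoxy-substituted iodophenols. No stereocentre is formed. Two selectivities are needed: CO insertion before alkynylation, which CO pressure and the di-ortho-substituted, electron-rich arylpalladium favour, and six- over five-membered closure, which passage through 9 secures because the aminoenone offers only its β-carbon to the phenol and no alkyne for 5-exo-dig attack to the aurone. The site of the carbonyl is unambiguous because iodine sits on the only A-ring carbon that is ortho to the phenol.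

Step 4
Reactants: 10 5,6,7,8-tetramethoxy-2-(4-methoxyphenyl)chromen-4-one
Product: 12 3-hydroxy-5,6,7,8-tetramethoxy-2-(4-methoxyphenyl)chromen-4-one, via flavone oxide 11 (not isolated)
Conditions: DMDO (acetone solution, 3 equiv), CH2Cl2, 0 °C to rt; then TsOH·H2O (cat.), CH2Cl2, rt
Reagents that add atoms: dimethyldioxirane, CC1(C)OO1
Why: Electrophilic epoxidation of the C2=C3 enol-ether alkene by the dioxirane gives the 2,3-oxide, which under acid opens at C2 to the aryl- and oxygen-stabilised cation and loses H3 to give the flavonol (epoxidation–isomerisation of a flavone).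

Step 5
Reactants: 12 3-hydroxy-5,6,7,8-tetramethoxy-2-(4-methoxyphenyl)chromen-4-one
Product: 13 3,5,6,7,8-pentamethoxy-2-(4-methoxyphenyl)chromen-4-one
Conditions: MeI, K2CO3, acetone, reflux
Reagents that add atoms: iodomethane, CI
Why: Williamson O-methylation of the only free hydroxyl in the molecule, the acidic 3-OH of the flavonol.

Step 6
Reactants: 13 3,5,6,7,8-pentamethoxy-2-(4-methoxyphenyl)chromen-4-one
Product: 14 5-hydroxy-3,6,7,8-tetramethoxy-2-(4-methoxyphenyl)chromen-4-one (5-hydroxyauranetin)
Conditions: BCl3 (1 M in CH2Cl2, 1.5 equiv), CH2Cl2, −78 to 0 °C; then 1 M aq. HCl, rt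
Reagents that add atoms: none
Why: BCl3 binds C4=O and the peri 5-OMe oxygen in a six-membered chelate and chloride removes that methyl by SN2 (chelation-directed Lewis-acid ether cleavage), which at low temperature should outrun cleavage of the 3-OMe (five-membered chelate) and of the unchelated 6-, 7-, 8- and 4'-OMe groups.

**Compound list**
1 | 1,2,3,4-tetramethoxybenzene | COc1ccc(OC)c(OC)c1OC | starting material
2 | 2,3,4,5-tetramethoxyphenyllithium | [Li]c1cc(OC)c(OC)c(OC)c1OC | intermediate
3 | dimethyl (2,3,4,5-tetramethoxyphenyl)boronate | COB(OC)c1cc(OC)c(OC)c(OC)c1OC | intermediate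
4 | 2,3,4,5-tetramethoxyphenol | COc1cc(O)c(OC)c(OC)c1OC | intermediate
5 | 2-iodo-3,4,5,6-tetramethoxyphenol | COc1c(O)c(I)c(OC)c(OC)c1OC | intermediate
6 | 4-ethynylanisole | C#Cc1ccc(OC)cc1 | starting material
7 | carbon monoxide | [C-]#[O+] | starting material
8 | 1-(2-hydroxy-3,4,5,6-tetramethoxyphenyl)-3-(4-methoxyphenyl)prop-2-yn-1-one | COc1ccc(C#CC(=O)c2c(O)c(OC)c(OC)c(OC)c2OC)cc1 | intermediate
9 | (E)-3-(diethylamino)-1-(2-hydroxy-3,4,5,6-tetramethoxyphenyl)-3-(4-methoxyphenyl)prop-2-en-1-one (drawn as E; either geometry can cyclise) | CCN(CC)/C(=C/C(=O)c1c(O)c(OC)c(OC)c(OC)c1OC)c1ccc(OC)cc1 | intermediate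
10 | 5,6,7,8-tetramethoxy-2-(4-methoxyphenyl)chromen-4-one (tangeretin) | COc1ccc(-c2cc(=O)c3c(OC)c(OC)c(OC)c(OC)c3o2)cc1 | intermediate
11 | 2,3-epoxy-5,6,7,8-tetramethoxy-2-(4-methoxyphenyl)chroman-4-one (2,3-oxide of 10; cis-fused, racemic, one enantiomer drawn) | COc1ccc(cc1)[C@]23O[C@H]2C(=O)c2c(OC)c(OC)c(OC)c(OC)c2O3 | intermediate
12 | 3-hydroxy-5,6,7,8-tetramethoxy-2-(4-methoxyphenyl)chromen-4-one | COc1ccc(-c2oc3c(OC)c(OC)c(OC)c(OC)c3c(=O)c2O)cc1 | intermediate
13 | 3,5,6,7,8-pentamethoxy-2-(4-methoxyphenyl)chromen-4-one | COc1ccc(-c2oc3c(OC)c(OC)c(OC)c(OC)c3c(=O)c2OC)cc1 | intermediate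
14 | 5-hydroxy-3,6,7,8-tetramethoxy-2-(4-methoxyphenyl)chromen-4-one (5-hydroxyauranetin) | COc1ccc(-c2oc3c(OC)c(OC)c(OC)c(O)c3c(=O)c2OC)cc1 | target

**Step count**
Total steps: 6. Longest linear sequence: 6 steps (1 to 14).

**Steps most likely to fail**

Step 3. The arylpalladium may couple with the alkyne before CO inserts and then close to a 2-arylbenzofuran, the aroylpalladium may be intercepted by Et2NH to give the diethylamide, or the ynone may close in the five-membered sense to the aurone. The fallback sets out from 4 and comes back to the route at 10 by the chalcone route, which does not use palladium or CO. Phenol 4 would be C-acetylated at its only free ring carbon (AcOH, BF3·OEt2, 90 °C) to 1-(2-hydroxy-3,4,5,6-tetramethoxyphenyl)ethanone F1. Claisen–Schmidt condensation of this ketone with 4-methoxybenzaldehyde (KOH, EtOH, rt) should give (E)-1-(2-hydroxy-3,4,5,6-tetramethoxyphenyl)-3-(4-methoxyphenyl)prop-2-en-1-one F2. Oxidative cyclisation of the chalcone with catalytic I2 in DMSO at 120 °C should then give 10.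

Step 6. The Lewis acid may also remove the 3-O-methyl group, which chelates to the same carbonyl, or go on to cleave the 6-OMe once the 5-O–boron chelate has formed. The fallback sets out from 12 and comes back at 14 by inverting the order of the last two operations, so that a chemoselective alkylation replaces the chemoselective dealkylation. Flavonol 12 would be demethylated at the peri position (anhydrous AlCl3, MeCN, rt to 50 °C) to 3,5-dihydroxy-6,7,8-trimethoxy-2-(4-methoxyphenyl)chromen-4-one F3, in which no 3-OMe is at risk. The 3-OH would then be methylated selectively (MeI, 1.05 equiv, K2CO3, acetone, rt). The 5-OH is strongly hydrogen-bonded to C4=O and is the least nucleophilic hydroxyl, so this should give 14.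

Step 4. Epoxidation of the carbonyl-deactivated alkene may be slow enough for oxidation of the electron-rich aryl rings to compete, and the epoxide may open toward ring-contracted or cleaved products instead of isomerising to the flavonol. The fallback sets out from 10 and comes back at 12 by an anionic C–H functionalisation. Deprotonation at C3 with LDA (THF, −78 °C) should give 3-lithio-5,6,7,8-tetramethoxy-2-(4-methoxyphenyl)chromen-4-one F4, stabilised by the adjacent carbonyl. Trapping with B(OMe)3 would give dimethyl [5,6,7,8-tetramethoxy-2-(4-methoxyphenyl)-4-oxochromen-3-yl]boronate F5, and oxidation with H2O2/AcOH (0 °C to rt) should give 12.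

**Further compounds**
F1 | step 3 | 1-(2-hydroxy-3,4,5,6-tetramethoxyphenyl)ethanone | CC(=O)c1c(O)c(OC)c(OC)c(OC)c1OC
F2 | step 3 | (E)-1-(2-hydroxy-3,4,5,6-tetramethoxyphenyl)-3-(4-methoxyphenyl)prop-2-en-1-one | COc1ccc(/C=C/C(=O)c2c(O)c(OC)c(OC)c(OC)c2OC)cc1
F3 | step 6 | 3,5-dihydroxy-6,7,8-trimethoxy-2-(4-methoxyphenyl)chromen-4-one | COc1ccc(-c2oc3c(OC)c(OC)c(OC)c(O)c3c(=O)c2O)cc1
F4 | step 4 | 3-lithio-5,6,7,8-tetramethoxy-2-(4-methoxyphenyl)chromen-4-one | [Li]c1c(-c2ccc(OC)cc2)oc2c(OC)c(OC)c(OC)c(OC)c2c1=O
F5 | step 4 | dimethyl [5,6,7,8-tetramethoxy-2-(4-methoxyphenyl)-4-oxochromen-3-yl]boronate | COB(OC)c1c(-c2ccc(OC)cc2)oc2c(OC)c(OC)c(OC)c(OC)c2c1=O
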